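**Retrosynthetic overview**

1. The (R)-piperidine is taken back to an 8-(2,3-dihydropyridin-6-yl)flavone (C2=N and C3=C4 in piperidine numbering). A chiral phosphoric acid/Hantzsch ester transfer hydrogenation reduces it last, at C4 and then at C2, so the stereocenter is set at the end on the unprotected flavone.
2. Key disconnection: the piperidine C3–C4 bond. The enamine carbon of a C8 ketimine (future C3, the methyl of an 8-acetyl group) attacks an N-tethered oxocarbenium carbon (future C4) and ethanol is lost. This cuts the nitrogen ring to 8-acetyl-7-hydroxy-5-methoxyflavone and 3,3-diethoxypropan-1-amine.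
3. Enabling feature: piperidine C2 is benzylic, bound to N, and ortho to the C7 phenol of ring A. At the ketimine level it is held by an O–H···N hydrogen bond, its only enolizable neighbour is the future C3, and the vinylogous-ester C4=O of ring C does not compete for the amine.
4. Ring C comes from carbonylative alkynylation/cyclization of an ortho-iodophenol with phenylacetylene and CO. The iodophenol comes from symmetric 1-(2,6-dihydroxy-4-methoxyphenyl)ethanone, whose two open ring positions are equivalent, so the acetyl group must end at C8 and the methoxy group at C5.
5. Order of ring formation: ring A is bought, the pyranone ring C is made in step 2, the nitrogen ring in step 3, and the stereocenter in step 4. No protecting groups are used.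

Key step: step 3

Remark: the target is the (R)-amine, so hydride must reach the Si face of the imine carbon; TRIP is used as the enantiomer that shields the Re face, and one calibration run settles the choice.

**Step 1**
Reactants: 1 1-(2,6-dihydroxy-4-methoxyphenyl)ethan-1-one
Product: 2 1-(2,6-dihydroxy-3-iodo-4-methoxyphenyl)ethan-1-one
Conditions: NIS (1.0 equiv), MeCN, −20 to 0 °C, dark
Reagents that add atoms: N-iodosuccinimide, O=C1CCC(=O)N1I
Why: Electrophilic aromatic iodination of this phloroglucinol-type ring needs no catalyst, and because the two open positions of 1 are equivalent by symmetry only one mono-iodide can form (iodine between a free OH and the OMe), while one equivalent at low temperature should hold back di-iodination.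

**Step 2**
Reactants: 2 1-(2,6-dihydroxy-3-iodo-4-methoxyphenyl)ethan-1-one; 3 phenylacetylene; 4 carbon monoxide
Product: 7 8-acetyl-7-hydroxy-5-methoxy-2-phenyl-4H-chromen-4-one, via ynone 5 (not isolated), via enaminone 6 (not isolated)
Conditions: PdCl2(dppf) (5 mol%), CO (10 bar), Et2NH, 100 °C; then 1 M HCl work-up
Reagents that add atoms: phenylacetylene, C#Cc1ccccc1; carbon monoxide, [C-]#[O+]
Why: A carbonylative Sonogashira coupling (oxidative addition to zerovalent palladium, CO insertion, alkynylation) should give ynone 5, diethylamine adds to it to give enaminone 6, and the only phenol ortho to the new acyl group (the one between the two acyl groups) closes the pyranone by addition–elimination with loss of diethylamine, which gives the flavone rather than the aurone and places the acetyl group at C8.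

**Step 3**
Reactants: 7 8-acetyl-7-hydroxy-5-methoxy-2-phenyl-4H-chromen-4-one; 8 3,3-diethoxypropan-1-amine
Product: 11 8-(2,3-dihydropyridin-6-yl)-7-hydroxy-5-methoxy-2-phenyl-4H-chromen-4-one, via ketimine 9 (not isolated), via ethoxy imine 10 (not isolated)
Conditions: 8 (1.1 equiv), EtOH, 3 Å MS, reflux; filter, evaporate; then TFA (10 equiv), CH2Cl2 (0.02 M), 0 °C to rt; cold aq NaHCO3 work-up under Ar
Reagents that add atoms: 3,3-diethoxypropan-1-amine, NCCC(OCC)OCC
Why: Proposed new method: the amine condenses with the acetyl C=O to the hydrogen-bonded ketimine 9; in TFA the acetal ionizes to an oxocarbenium ion, the enamine tautomer of the ketiminium attacks it through its CH2 carbon to close the C3–C4 bond and give ethoxy imine 10, and imine–enamine tautomerism then expels the second ethanol to leave the conjugated azadiene 11 as the thermodynamic sink. The closest known reaction type is the Friedländer annulation (Schiff base first, then an intramolecular aldol-type condensation that makes the C3–C4 bond of the pyridine ring), together with the acid-mediated closure of enaminones onto N-tethered acetals; new here is the use of a saturated aminoaldehyde acetal with a simple aryl methyl ketimine. The nitrogen ring closes in the 6-(enolendo)-exo-trig mode. The only new stereocenter, the ethoxy-bearing carbon of 10, is destroyed again by the elimination, so nothing has to be controlled. The step needs chemoselective imine formation at the acetyl carbonyl and closure through carbon: the first is secured by the O–H···N bond from the C7 phenol and the low electrophilicity of the vinylogous-ester C4=O of ring C, the second by ring size, since attack through N would give an azetidinium ring and attack through the phenol oxygen an eight-membered ring, while high dilution suppresses intermolecular arylation at C6.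

**Step 4**
Reactants: 11 8-(2,3-dihydropyridin-6-yl)-7-hydroxy-5-methoxy-2-phenyl-4H-chromen-4-one
Product: 13 7-hydroxy-5-methoxy-2-phenyl-8-[(2R)-piperidin-2-yl]-4H-chromen-4-one, via cyclic imine 12 (not isolated)
Conditions: TRIP (10 mol%, enantiomer chosen for the configuration of 13), Hantzsch ester (2.4 equiv), toluene/CHCl3 (1:1), 45 °C, Ar
Reagents that add atoms: none
Why: In this Brønsted acid-catalysed cascade transfer hydrogenation the phosphoric acid protonates the azadiene, Hantzsch ester adds hydride at the unhindered C4 (1,4-addition), reprotonation at C3 gives the iminium form of 12, and the second hydride is delivered to the Si face of C2 inside the chiral phosphate ion pair, which also binds the ortho phenol, so the acid enantiomer sets the (R)-center, while the flavone enone is inert to Hantzsch ester.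

**Compound list**

1 | 1-(2,6-dihydroxy-4-methoxyphenyl)ethan-1-one | CC(=O)c1c(O)cc(OC)cc1O | starting material
2 | 1-(2,6-dihydroxy-3-iodo-4-methoxyphenyl)ethan-1-one | CC(=O)c1c(O)cc(OC)c(I)c1O | intermediate
3 | phenylacetylene | C#Cc1ccccc1 | starting material
4 | carbon monoxide | [C-]#[O+] | starting material
5 | 1-(3-acetyl-2,4-dihydroxy-6-methoxyphenyl)-3-phenylprop-2-yn-1-one (ynone) | CC(=O)c1c(O)cc(OC)c(C(=O)C#Cc2ccccc2)c1O | intermediate
6 | 1-(3-acetyl-2,4-dihydroxy-6-methoxyphenyl)-3-(diethylamino)-3-phenylprop-2-en-1-one (enaminone, alkene geometry not defined) | CCN(CC)C(=CC(=O)c1c(OC)cc(O)c(C(C)=O)c1O)c1ccccc1 | intermediate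
7 | 8-acetyl-7-hydroxy-5-methoxy-2-phenyl-4H-chromen-4-one | COc1cc(O)c(C(C)=O)c2oc(-c3ccccc3)cc(=O)c12 | intermediate
8 | 3,3-diethoxypropan-1-amine | NCCC(OCC)OCC | starting material
9 | 8-[1-(3,3-diethoxypropylimino)ethyl]-7-hydroxy-5-methoxy-2-phenyl-4H-chromen-4-one (ketimine, C=N geometry not defined) | COc1cc(O)c(C(C)=NCCC(OCC)OCC)c2oc(-c3ccccc3)cc(=O)c12 | intermediate
10 | 8-(4-ethoxy-3,4,5,6-tetrahydropyridin-2-yl)-7-hydroxy-5-methoxy-2-phenyl-4H-chromen-4-one (racemic) | COc1cc(O)c(C2=NCCC(OCC)C2)c2oc(-c3ccccc3)cc(=O)c12 | intermediate
11 | 8-(2,3-dihydropyridin-6-yl)-7-hydroxy-5-methoxy-2-phenyl-4H-chromen-4-one | COc1cc(O)c(C2=NCCC=C2)c2oc(-c3ccccc3)cc(=O)c12 | intermediate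
12 | 7-hydroxy-5-methoxy-2-phenyl-8-(3,4,5,6-tetrahydropyridin-2-yl)-4H-chromen-4-one | COc1cc(O)c(C2=NCCCC2)c2oc(-c3ccccc3)cc(=O)c12 | intermediate
13 | 7-hydroxy-5-methoxy-2-phenyl-8-[(2R)-piperidin-2-yl]-4H-chromen-4-one | COc1cc(O)c([C@H]2CCCCN2)c2oc(-c3ccccc3)cc(=O)c12 | target

Total step count: 4. Longest linear sequence: 4 steps (from 1).

**Steps most likely to fail**

Step 3 (proposed new method). The enamine tautomer of the hydrogen-bonded ketiminium may be too scarce in TFA to trap the oxocarbenium ion, so that intermolecular condensation or hydrolysis back to the ketone takes over. The free-base azadiene may also tautomerize and air-oxidize to the pyridine during work-up. The fallback uses known chemistry and sets out from 7. Condensation with 3-chloropropan-1-amine hydrochloride and Et3N (EtOH, reflux) should give the N-(3-chloropropyl) ketimine F1. LDA (3.2 equiv, THF, −78 to 0 °C) then removes the phenol and methyl protons, and the 1-azaallyl anion closes the same C3–C4 bond by intramolecular C-alkylation (6-(enolendo)-exo-tet), a known ring closure of metalated N-(3-halopropyl) ketimines. After NH4Cl quench this gives cyclic imine 12, where the route is rejoined; 12 is then reduced under the step 4 conditions with 1.2 equivalents of Hantzsch ester.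

Step 4. Facial selectivity may be poor because the di-ortho-substituted aryl group twists out of the iminium plane and fits the catalyst pocket badly. The basic product may also sequester the acid and stall turnover, and kinetic protonation of the dienamine tautomer at C3 may divert material into a 1,2-reduction that leaves a ring alkene. The fallback sets out from 11 and replaces asymmetric catalysis by resolution. The same cascade with an achiral acid (diphenyl phosphate, 10 mol%) and Hantzsch ester should give the racemic piperidine F2. Crystallization from EtOH/EtOAc with mandelic acid (as a single enantiomer, whichever gives the less soluble salt of the (R)-amine) should give the mandelate salt F3, and cold aq NaHCO3 liberates 13, where the route ends.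

Step 2. Diethylamine may capture the acylpalladium intermediate (aminocarbonylation) before alkynylation. Oxidative addition of the electron-rich iodophenoxide may be slow, with protodeiodination, or the ynone may close 5-exo to the aurone. The fallback sets out from 1 and bypasses 2. Friedel–Crafts C-acylation with cinnamoyl chloride (AlCl3, CH2Cl2/nitrobenzene, 0 °C, kept cold to spare the methoxy group) at the one kind of open ring position should give the chalcone F4. Oxidative cyclization with I2 (10 mol%) in DMSO at 110 °C through the only phenol ortho to the cinnamoyl group then gives 7, where the route is rejoined.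

**Further compounds**

F1 | step 3 | 8-[1-(3-chloropropylimino)ethyl]-7-hydroxy-5-methoxy-2-phenyl-4H-chromen-4-one | COc1cc(O)c(C(C)=NCCCCl)c2oc(-c3ccccc3)cc(=O)c12
F2 | step 4 | racemic 7-hydroxy-5-methoxy-2-phenyl-8-(piperidin-2-yl)-4H-chromen-4-one | COc1cc(O)c(C2CCCCN2)c2oc(-c3ccccc3)cc(=O)c12
F3 | step 4 | (2R)-2-(7-hydroxy-5-methoxy-4-oxo-2-phenyl-4H-chromen-8-yl)piperidinium mandelate (one enantiomer of the acid, its stereocenter left unspecified in the SMILES) | COc1cc(O)c([C@H]2CCCC[NH2+]2)c2oc(-c3ccccc3)cc(=O)c12.[O-]C(=O)C(O)c1ccccc1
F4 | step 2 | (E)-1-(3-acetyl-2,4-dihydroxy-6-methoxyphenyl)-3-phenylprop-2-en-1-one | COc1cc(O)c(C(C)=O)c(O)c1C(=O)/C=C/c1ccccc1
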